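(The readings come from a simulation with made-up constants, noise included.)

In the south run the catalyst takes up its load sooner than the coupling partner is halved, so the hour is counted here in half-lives of the partner.

| flask | substrate | coupling partner | free catalyst | remark | time |
|---|---|---|---|---|---|
| north | 0.80 M | 0.60 equiv | 2.7 mol% | run made earlier |  |
| south-east | 0.80 M | 0.60 equiv | 3.7 mol% | run made earlier |  |
| south | 0.80 M | 0.60 equiv | 5.8 mol% | run made earlier |  |
| amber | 0.80 M | 0.600 equiv | 2.5 mol% |  | 1.0 h |
| violet | 0.80 M | 0.600 equiv | 4 mol% |  | 1.0 h |
| red | 0.80 M | 0.600 equiv | 6 mol% |  | 1.0 h |

| run | time / min | product / % | substrate / % |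
|---|---|---|---|
| north | 5.00 | 12.5 | 86.3 |
| north | 15.0 | 29.6 | 69.3 |
| north | 30.0 | 43.6 | 56.3 |
| north | 40.0 | 47.8 | 51.3 |
| north | 60.0 | 54.5 | 45.5 |
| south-east | 5.00 | 16.4 | 81.2 |
| south-east | 10.0 | 28.5 | 70.3 |
| south-east | 15.0 | 35.9 | 63.2 |
| south-east | 30.0 | 49.5 | 49.7 |
| south-east | 60.0 | 57.6 | 42.6 |
| south | 5.00 | 23.3 | 74.4 |
| south | 15.0 | 45.0 | 54.0 |
| south | 30.0 | 54.4 | 43.5 |
| south | 40.0 | 56.6 | 41.6 |
| south | 60.0 | 59.0 | 39.2 |

(scatter of a reading: 0.5 percentage points)

- the numbers in the tables scatter with a standard deviation of 0.5 percentage points
- steps under discussion: coupling partner + catalyst intermediate A <-> catalyst intermediate B; catalyst intermediate C -> free catalyst + product; substrate + free catalyst <-> catalyst intermediate A; catalyst intermediate B -> by-product + catalyst intermediate C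
- "hardly changes" means that all values lie within two and a half points (for a concentration: within two and a half percent of the largest)

* amount of product at the end, in percent of the substrate charged for amber, violet, red, in this order
* the shape of the row from first to last (rises all the way / falls all the way / falls, then rises / hardly changes / rises, then falls)

The first rung stands before the first reading. At 5.00 min the south run already lacks 2.30% of its substrate from the balance, and at 60.0 min it lacks 1.80%, against 5.8 mol% of catalyst. This reads as substrate held on the catalyst, at a level that barely moves within the scatter.

The next rung is the partner, the limiting reagent. Each product costs one partner, so what stands of it, as a fraction of the substrate charged, is 0.60 equiv less the product. By 60.0 min the north run has gone through 3.45 halvings, the south-east run 4.64 and the south run 5.91. Read from these last readings, one half-life lasts on average 17.4 min in the north run and 10.2 min in the south run.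

From north to south-east the loading grows by a factor of 1.37 and the halvings by a factor of 1.35, so between these two runs the count follows the loading. The south run, against the north run, falls behind at a factor of 1.71 for a loading factor of 2.15, but its last reading leaves 1.00% of the substrate charged, with a scatter of 0.5 percentage points.

The last rung is the hour itself. Scaling by loading from the north run, amber gets 3.19 halvings; this halving count, the number of half-lives of the partner that fit into a flask's hour, comes to 5.02 for violet, scaled from south-east, and 6.11 for red, scaled from south. My reckoning of the product is then 53.4%, 58.2% and 59.1%, rising towards the charge of partner.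

The forecast is 53.4%, 58% and 59.1%, a row that rises all the way, with the “product ceiling is set by the coupling partner”.

The flasks give 53.2%, 57.6% and 59.4%, a row that rises all the way.

    coupling partner + catalyst intermediate A ⇌ catalyst intermediate B (K = 1.30 L mol⁻¹, k = 6.30 L mol⁻¹ min⁻¹)
    catalyst intermediate C → free catalyst + product (k = 13.0 min⁻¹)
    substrate + free catalyst ⇌ catalyst intermediate A (K = 0.900 L mol⁻¹, k = 74.0 L mol⁻¹ min⁻¹)
    catalyst intermediate B → by-product + catalyst intermediate C (k = 360 min⁻¹)

In amber at 1.00 h, the binding of substrate to free catalyst relaxes with a half-life of 0.00626 min and the binding of the coupling partner to catalyst intermediate A with one of 0.133 min, each step taken alone, both far shorter than the reckoned average of 18.8 min for one halving of the partner. At that time amber's catalyst stands as 74.6% free catalyst, 24.7% catalyst intermediate A, 0.641% catalyst intermediate C and 0.0231% catalyst intermediate B, while 11% of its partner is left, which is 3.15 halvings against a count of 3.19. Red, with a count of 6.11, has 1.1% of its partner left at 1.00 h, which is 6.51 halvings.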